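All runs were generated by integration for an exercise, noise included.

Whether to hold cedar on to 4.0 h or spend more partner on it turns on what has slowed it.

| flask | left-handed substrate | right-handed substrate | partner | protic impurity | free catalyst | remark | time |
|---|---|---|---|---|---|---|---|
| cedar | 10 mM | 10 mM | 11 mM | 2 mM | 20 µM | the very flask that is asked about, followed so far |  |
| alder | 10 mM | 10 mM | 11 mM | 4 mM | 20 µM | run made earlier |  |
| flask | 10 mM | 10 mM | 11.0 mM | 2.00 mM | 20 µM |  | 4.0 h |

- cedar (time / min: left-handed substrate / %, right-handed substrate / %, left-handed product / %): 15.0: 45.2, 45.9, 4.1; 40.0: 40.9, 44.5, 8.7; 80.0: 37.1, 41.7, 9.9; 120: 35.6, 40.4, 11.8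
- alder (time / h: left-handed substrate / %, right-handed substrate / %, left-handed product / %): 0.333: 45.4, 46.9, 3.5; 1.00: 40.0, 44.1, 8.9; 2.00: 39.4, 42.6, 8.9; 3.00: 38.5, 41.7, 9.4

(standard deviation of a reading: 1 percentage point)

1. part of the left-handed substrate and right-handed substrate charged together that has reacted at 4.0 h
2. excess of left-handed product over right-handed product in the product at 4.0 h
3. excess of right-handed substrate over left-handed substrate among what is left of the two at 4.0 h

Count turnovers (the turnover number): substrate reacted per catalyst charged. By 120 min cedar has reacted 24.0%, which is 240 turnovers, and by these scattered readings its rate has fallen about 8.48 times.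

Two colleagues disagree. The second says the impurity takes partner one for one, which leaves cedar 9.00 mM of working partner, room for 45.0% reacted, and that the flask slows as partner goes. The first says the catalyst is dying and cedar will level off. The readings favour the first on the slowing: by the second's own count, cedar has 4.20 mM of partner left, about half of its working partner, which is too little fall to match the rate.

But the second has a reply, the count per working partner: cedar reads 26.7 /mM, meaning turnovers divided by partner charged less impurity, and alder at 2.00 h reads 25.7 /mM, although alder has more impurity.

I carry that count forward from cedar's 26.7 /mM, taking alder as the later part of the same curve. Alder's reaches 28.3 /mM at 3.00 h. If the next hour adds 0.5 of the last hour's gain, the count at 4.0 h is 29.6 /mM, so the flask, which is cedar continued, stands near 26.6% reacted. Alder's last hour gained 1.8 percentage points reacted against a scatter of 1 point per reading, so my figure is an estimate and no bound.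

The forecast, from the first side and a little above my figure, gives 28%, −2% and 6.5%, holding that “more impurity means earlier catalyst death”.

The flask gives 26.6%, 0.659% and 5.78%.

    partner + protic impurity → quenched reagent (k = 2.07 /M/s)
    free catalyst + right-handed substrate ⇌ catalyst intermediate B (K = 50.0 /M, k = 19000 /M/s)
    left-handed product ⇌ right-handed product (k = 2.03 × 10⁻⁴ /s)
    partner + catalyst intermediate B → free catalyst + right-handed product (k = 21.5 /M/s)
    partner + catalyst intermediate A → free catalyst + left-handed product (k = 59.7 /M/s)
    2 free catalyst → spent catalyst (k = 50.9 /M/s)
    free catalyst + left-handed substrate ⇌ catalyst intermediate A (K = 26.3 /M, k = 3030 /M/s)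

The first side holds on the slowing, though the impurity went to partner, with quenched reagent at 2.00 mM. In the flask at 4.00 h, 91.9% of the catalyst is spent. Partner, with 33% of its charge still there, has a half-life at that time of 17 h by the step to left-handed product alone, longer than the time held. The flask's count is 29.6 /mM, above cedar's 26.7 /mM at 120 min. The second side has its ground where more partner is charged: at 19 mM the flask's count gives 50.3%, cedar's 26.7 /mM gives 45.3%, and that neighbour flask reaches 45.3%.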